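Hydroazulene numbering used below: C1–C2–C3(OH, iPr)–C3a(H)–C4(O‑anisoyl)–C5–C6(Me)=C7–C8(O‑angeloyl)–C8a(Me).
Retrosynthesis: the two esters are cut last, then C6=C7 (ring‑closing metathesis), then C4–C5 (methallyl addition to a C4 aldehyde), then C1–C2 and C3–C3a together (radical [3+2] annulation).
Enabling feature: quaternary C8a carries both the ring CH2 (C1) and the ring‑fusion carbon C3a, so an open‑chain C8a bearing CH2I and ethynyl is a three‑carbon radical/acceptor unit; C2 and the tertiary carbinol C3 with its isopropyl group are an α‑isopropylvinyl boronate.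
Forward order: acyclic C8/C8a stereodiad, then the cyclopentane by annulation, then the C4 aldehyde and carbinol, then the seven‑membered ring by metathesis, then the two esterifications.
Stereochemistry: C8 from a catalytic asymmetric acetate aldol; C8a from two Fráter–Seebach alkylations; C3 from 1,3‑induction in the ring closure and retentive C–B oxidation; C3a by equilibration; C4 by chelation control.
Key step: step 7

Remark: boronate 12 is taken as a catalogue reagent; the E/Z composition of the exocyclic iodoalkene in 13 and 14 is immaterial, because that carbon becomes the aldehyde carbon of 17.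

Step 1
Reactants: 1 acrolein; 2 1-(tert-butyldimethylsilyloxy)-1-methoxyethene
Product: 4 methyl (3S)-3-hydroxypent-4-enoate, via trichlorosilyl ether 3 (not isolated)
Conditions: SiCl4 (1.1 equiv), binaphthyldiamine-derived chiral bisphosphoramide (5 mol%, antipode that gives the S alcohol), CH2Cl2, −78 °C; then sat. aq NaHCO3
Reagents that add atoms: none
Why: Lewis-base-catalysed SiCl4 Mukaiyama acetate aldol, for which conjugated aldehydes are the best substrates; the chiral phosphoramide-bound silicon cation differentiates the aldehyde faces and should set C8.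

Step 2
Reactants: 4 methyl (3S)-3-hydroxypent-4-enoate
Product: 6 methyl (2R,3R)-3-hydroxy-2-methylpent-4-enoate, via dilithium dianion 5 (not isolated)
Conditions: LiN(iPr)2 (2.2 equiv), THF, −78 → −20 °C; MeI, DMPU, −78 → −10 °C; then H2O
Reagents that add atoms: iodomethane, CI
Why: Fráter–Seebach alkylation; the chelated dilithium alkoxide–enolate should be methylated on the face opposite the vinyl group, giving the 2,3-anti product.

Step 3
Reactants: 6 methyl (2R,3R)-3-hydroxy-2-methylpent-4-enoate
Product: 8 methyl (2R,3R)-3-hydroxy-2-(iodomethyl)-2-methylpent-4-enoate, via dilithium dianion 7 (not isolated)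
Conditions: LiN(iPr)2 (2.3 equiv), THF/DMPU, −78 → −15 °C; CH2I2 (4 equiv), −78 → −10 °C; then cold H2O
Reagents that add atoms: diiodomethane, ICI
Why: second Fráter–Seebach alkylation (SN2 on CH2I2); the tetrasubstituted chelated enolate should again be attacked anti to the vinyl group, so the order methyl first, iodomethyl second fixes quaternary C8a, and the product has no α-hydrogen through which the iodide could eliminate.

Step 4
Reactants: 8 methyl (2R,3R)-3-hydroxy-2-(iodomethyl)-2-methylpent-4-enoate
Product: 9 methyl (2R,3R)-3-[tert-butyl(dimethyl)silyl]oxy-2-(iodomethyl)-2-methylpent-4-enoate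
Conditions: TBSOTf, 2,6-lutidine, CH2Cl2, −78 → 0 °C
Reagents that add atoms: tert-butyldimethylsilyl trifluoromethanesulfonate, CC(C)(C)[Si](C)(C)OS(=O)(=O)C(F)(F)F
Why: silylation of a hindered secondary allylic alcohol with the reactive silyl triflate; the ester and the neopentyl iodide are inert.

Step 5
Reactants: 9 methyl (2R,3R)-3-[tert-butyl(dimethyl)silyl]oxy-2-(iodomethyl)-2-methylpent-4-enoate
Product: 10 (2R,3R)-3-[tert-butyl(dimethyl)silyl]oxy-2-(iodomethyl)-2-methylpent-4-enal
Conditions: iBu2AlH (1.2 equiv), CH2Cl2, −78 °C; then aq potassium sodium tartrate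
Reagents that add atoms: none
Why: partial reduction of an α-quaternary ester; the hindered aluminium hemiacetal should survive at −78 °C and give the aldehyde only on work-up, and the alkyl iodide is not reduced under these conditions.

Step 6
Reactants: 10 (2R,3R)-3-[tert-butyl(dimethyl)silyl]oxy-2-(iodomethyl)-2-methylpent-4-enal
Product: 11 tert-butyl{[(3R,4S)-4-(iodomethyl)-4-methylhex-1-en-5-yn-3-yl]oxy}dimethylsilane
Conditions: dimethyl (1-diazo-2-oxopropyl)phosphonate, K2CO3, MeOH, 0 °C → rt
Reagents that add atoms: dimethyl (1-diazo-2-oxopropyl)phosphonate, CC(=O)C(=[N+]=[N-])P(=O)(OC)OC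
Why: Ohira–Bestmann (Seyferth–Gilbert) homologation; the aldehyde has no α-hydrogen, so the basic methanol cannot epimerise it, and the neopentyl iodide is inert to SN2 attack.

Step 7
Reactants: 11 tert-butyl{[(3R,4S)-4-(iodomethyl)-4-methylhex-1-en-5-yn-3-yl]oxy}dimethylsilane; 12 4,4,5,5-tetramethyl-2-(3-methylbut-1-en-2-yl)-1,3,2-dioxaborolane
Product: 13 2-[(1S,3S)-3-[(1R)-1-{[tert-butyl(dimethyl)silyl]oxy}prop-2-en-1-yl]-2-(iodomethylidene)-3-methyl-1-(propan-2-yl)cyclopentyl]-4,4,5,5-tetramethyl-1,3,2-dioxaborolane (E/Z mixture)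
Conditions: 12 (4 equiv), (Bu3Sn)2 (10 mol%), sunlamp, benzene, 80 °C
Reagents that add atoms: none
Why: Iodine-atom-transfer radical [3+2] annulation, the known annulation of homopropargyl iodides with alkenes: Bu3Sn• abstracts iodine from 11, the primary radical adds to the CH2 terminus of the boron-activated alkene 12, the tertiary α-boryl radical closes onto the ethynyl group, and the vinyl radical takes iodine from the next molecule of 11. The ring closes in the 5-exo-dig mode. The new stereocentre C3 should be set by 1,3-induction from quaternary C8a in a chair-like transition state that keeps the isopropyl group and the large silyloxyallyl substituent pseudo-equatorial, hence cis, leaving the small planar boronate cis to the methyl group. An alkyne is the acceptor because a 1,2-alkynyl shift of the homopropargyl radical is slow, whereas a vinyl group on C8a would migrate; iodine transfer to the stabilised α-boryl radical is unfavourable, so cyclisation should precede chain transfer. The step needs 5-exo-dig closure to outrun 6-exo attack on the C7 vinyl group and 1,5-hydrogen transfer from C8–H, which the geminal placement of radical chain and alkyne on C8a favours, and excess 12 secures the first addition.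

Step 8
Reactants: 13 cyclopentyl boronate from step 7
Product: 14 (1R,3S)-3-[(1R)-1-{[tert-butyl(dimethyl)silyl]oxy}prop-2-en-1-yl]-2-(iodomethylidene)-3-methyl-1-(propan-2-yl)cyclopentan-1-ol
Conditions: 30% H2O2, 2 M NaOH, THF, 0 °C → rt
Reagents that add atoms: hydrogen peroxide, OO
Why: oxidation of a tertiary alkyl pinacol boronate by 1,2-shift of carbon from boron to oxygen with retention, so the hydroxyl takes the place of boron at C3; the iodoalkene and the silyl ether should tolerate cold alkaline peroxide.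

Step 9
Reactants: 14 iodoalkene alcohol from step 8
Product: 17 (1R,2R,5S)-5-[(1R)-1-{[tert-butyl(dimethyl)silyl]oxy}prop-2-en-1-yl]-2-hydroxy-5-methyl-2-(propan-2-yl)cyclopentane-1-carbaldehyde, via alkenylboronate 15 (not isolated), via epimeric aldehyde 16 (not isolated)
Conditions: tBuLi (3.3 equiv), Et2O, −78 °C; B(OMe)3, −78 °C → rt; 30% H2O2, aq NaHCO3, 0 °C; then Et3N (cat.), CH2Cl2, rt
Reagents that add atoms: hydrogen peroxide, OO
Why: iodine–lithium exchange, borylation and oxidation give the enol and hence the aldehyde; C3a is the only epimerisable centre and amine base should equilibrate it to the isomer with formyl trans to isopropyl and to the C8a side chain and cis to the hydroxyl (hydrogen bond).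

Step 10
Reactants: 17 hydroxy aldehyde from step 9; 18 2-methylallylmagnesium chloride
Product: 19 (1R,2S,3S)-3-[(1R)-1-{[tert-butyl(dimethyl)silyl]oxy}prop-2-en-1-yl]-2-[(1S)-1-hydroxy-3-methylbut-3-en-1-yl]-3-methyl-1-(propan-2-yl)cyclopentan-1-ol
Conditions: CH2=C(CH3)CH2MgCl (3.5 equiv), THF, −78 °C; then aq NH4Cl
Reagents that add atoms: none
Why: chelation-controlled Grignard addition; the magnesium alkoxide at C3 chelates the aldehyde oxygen and the allyl group should be delivered to the chelate face flanked by C3a–H, away from quaternary C8a, which sets C4 as S.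

Step 11
Reactants: 19 diene diol from step 10
Product: 20 (3R,3aS,4S,8R,8aS)-8-{[tert-butyl(dimethyl)silyl]oxy}-6,8a-dimethyl-3-(propan-2-yl)-1,2,3,3a,4,5,8,8a-octahydroazulene-3,4-diol
Conditions: second-generation Hoveyda–Grubbs catalyst RuCl2(H2IMes)(=CH-C6H4-2-OiPr) (10 mol%), 1,4-benzoquinone (20 mol%), toluene (3 mM), 80 °C
Reagents that add atoms: none
Why: ring-closing metathesis of a monosubstituted and a 1,1-disubstituted alkene closes the seven-membered ring as the trisubstituted C6=C7 alkene with loss of ethene; the trans ring fusion is already fixed and free hydroxyl groups are tolerated by the ruthenium carbene.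

Step 12
Reactants: 20 bicyclic diol from step 11; 21 4-methoxybenzoyl chloride
Product: 22 (3R,3aS,4S,8R,8aS)-8-{[tert-butyl(dimethyl)silyl]oxy}-3-hydroxy-6,8a-dimethyl-3-(propan-2-yl)-1,2,3,3a,4,5,8,8a-octahydroazulen-4-yl 4-methoxybenzoate
Conditions: 21, Et3N, DMAP (20 mol%), CH2Cl2, 0 °C → rt
Reagents that add atoms: none
Why: DMAP-catalysed acylation should occur only at the secondary C4 hydroxyl; the tertiary C3 hydroxyl does not acylate under these conditions and C8 is silyl-protected.

Step 13
Reactants: 22 silyl ether from step 12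
Product: 23 (3R,3aS,4S,8R,8aS)-3,8-dihydroxy-6,8a-dimethyl-3-(propan-2-yl)-1,2,3,3a,4,5,8,8a-octahydroazulen-4-yl 4-methoxybenzoate
Conditions: HF·pyridine, pyridine, THF, 0 °C → rt
Reagents that add atoms: none
Why: buffered fluoride cleavage of the silyl ether; the conditions are not basic, so the aryl ester should neither migrate nor be cleaved, and the tertiary alcohol is untouched.

Step 14
Reactants: 23 diol monoester from step 13; 24 angelic acid
Product: 26 (3R,3aS,4S,8R,8aS)-3-hydroxy-4-[(4-methoxybenzoyl)oxy]-6,8a-dimethyl-3-(propan-2-yl)-1,2,3,3a,4,5,8,8a-octahydroazulen-8-yl (2Z)-2-methylbut-2-enoate (target), via mixed anhydride 25 (not isolated)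
Conditions: 24, 2,4,6-trichlorobenzoyl chloride, Et3N, toluene, rt; then 23, 75 °C
Reagents that add atoms: none
Why: Yamaguchi-type esterification through the mixed anhydride without DMAP, a protocol used for hindered secondary alcohols and angelic acid because it avoids Z→E isomerisation to the tiglate; the tertiary hydroxyl is not acylated.

Compound list
1 | acrolein (prop-2-enal) | C=CC=O | starting material
2 | 1-(tert-butyldimethylsilyloxy)-1-methoxyethene | C=C(OC)O[Si](C)(C)C(C)(C)C | starting material
3 | methyl (3S)-3-(trichlorosilyloxy)pent-4-enoate | C=C[C@@H](O[Si](Cl)(Cl)Cl)CC(=O)OC | intermediate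
4 | methyl (3S)-3-hydroxypent-4-enoate | C=C[C@@H](O)CC(=O)OC | intermediate
5 | dilithium alkoxide–enolate of 4 | C=C[C@@H]([O-])C=C([O-])OC.[Li+].[Li+] | intermediate
6 | methyl (2R,3R)-3-hydroxy-2-methylpent-4-enoate | C=C[C@@H](O)[C@@H](C)C(=O)OC | intermediate
7 | dilithium alkoxide–enolate of 6 | C=C[C@@H]([O-])C(C)=C([O-])OC.[Li+].[Li+] | intermediate
8 | methyl (2R,3R)-3-hydroxy-2-(iodomethyl)-2-methylpent-4-enoate | C=C[C@@H](O)[C@@](C)(CI)C(=O)OC | intermediate
9 | methyl (2R,3R)-3-[tert-butyl(dimethyl)silyl]oxy-2-(iodomethyl)-2-methylpent-4-enoate | C=C[C@@H](O[Si](C)(C)C(C)(C)C)[C@@](C)(CI)C(=O)OC | intermediate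
10 | (2R,3R)-3-[tert-butyl(dimethyl)silyl]oxy-2-(iodomethyl)-2-methylpent-4-enal | C=C[C@@H](O[Si](C)(C)C(C)(C)C)[C@@](C)(CI)C=O | intermediate
11 | tert-butyl{[(3R,4S)-4-(iodomethyl)-4-methylhex-1-en-5-yn-3-yl]oxy}dimethylsilane | C=C[C@@H](O[Si](C)(C)C(C)(C)C)[C@@](C)(CI)C#C | intermediate
12 | 4,4,5,5-tetramethyl-2-(3-methylbut-1-en-2-yl)-1,3,2-dioxaborolane | CC(C)C(=C)B1OC(C)(C)C(C)(C)O1 | starting material
13 | 2-[(1S,3S)-3-[(1R)-1-{[tert-butyl(dimethyl)silyl]oxy}prop-2-en-1-yl]-2-(iodomethylidene)-3-methyl-1-(propan-2-yl)cyclopentyl]-4,4,5,5-tetramethyl-1,3,2-dioxaborolane | C=C[C@@H](O[Si](C)(C)C(C)(C)C)[C@@]1(C)CC[C@@](B2OC(C)(C)C(C)(C)O2)(C(C)C)C1=CI | intermediate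
14 | (1R,3S)-3-[(1R)-1-{[tert-butyl(dimethyl)silyl]oxy}prop-2-en-1-yl]-2-(iodomethylidene)-3-methyl-1-(propan-2-yl)cyclopentan-1-ol | C=C[C@@H](O[Si](C)(C)C(C)(C)C)[C@@]1(C)CC[C@@](O)(C(C)C)C1=CI | intermediate
15 | dimethyl alkenylboronate corresponding to 14 (B(OMe)2 in place of I) | C=C[C@@H](O[Si](C)(C)C(C)(C)C)[C@@]1(C)CC[C@@](O)(C(C)C)C1=CB(OC)OC | intermediate
16 | (1S,2R,5S)-epimer of 17 (formyl cis to isopropyl) | C=C[C@@H](O[Si](C)(C)C(C)(C)C)[C@@]1(C)CC[C@@](O)(C(C)C)[C@H]1C=O | intermediate
17 | (1R,2R,5S)-5-[(1R)-1-{[tert-butyl(dimethyl)silyl]oxy}prop-2-en-1-yl]-2-hydroxy-5-methyl-2-(propan-2-yl)cyclopentane-1-carbaldehyde | C=C[C@@H](O[Si](C)(C)C(C)(C)C)[C@@]1(C)CC[C@@](O)(C(C)C)[C@@H]1C=O | intermediate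
18 | 2-methylallylmagnesium chloride | CC(=C)C[Mg]Cl | starting material
19 | (1R,2S,3S)-3-[(1R)-1-{[tert-butyl(dimethyl)silyl]oxy}prop-2-en-1-yl]-2-[(1S)-1-hydroxy-3-methylbut-3-en-1-yl]-3-methyl-1-(propan-2-yl)cyclopentan-1-ol | C=C[C@@H](O[Si](C)(C)C(C)(C)C)[C@@]1(C)CC[C@@](O)(C(C)C)[C@@H]1[C@@H](O)CC(C)=C | intermediate
20 | (3R,3aS,4S,8R,8aS)-8-{[tert-butyl(dimethyl)silyl]oxy}-6,8a-dimethyl-3-(propan-2-yl)-1,2,3,3a,4,5,8,8a-octahydroazulene-3,4-diol | CC(C)(C)[Si](C)(C)O[C@@H]1C=C(C)C[C@H](O)[C@@H]2[C@]1(C)CC[C@@]2(O)C(C)C | intermediate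
21 | 4-methoxybenzoyl chloride | COc1ccc(cc1)C(Cl)=O | starting material
22 | (3R,3aS,4S,8R,8aS)-8-{[tert-butyl(dimethyl)silyl]oxy}-3-hydroxy-6,8a-dimethyl-3-(propan-2-yl)-1,2,3,3a,4,5,8,8a-octahydroazulen-4-yl 4-methoxybenzoate | CC(C)(C)[Si](C)(C)O[C@@H]1C=C(C)C[C@H](OC(=O)c2ccc(OC)cc2)[C@@H]2[C@]1(C)CC[C@@]2(O)C(C)C | intermediate
23 | (3R,3aS,4S,8R,8aS)-3,8-dihydroxy-6,8a-dimethyl-3-(propan-2-yl)-1,2,3,3a,4,5,8,8a-octahydroazulen-4-yl 4-methoxybenzoate | O[C@@H]1C=C(C)C[C@H](OC(=O)c2ccc(OC)cc2)[C@@H]2[C@]1(C)CC[C@@]2(O)C(C)C | intermediate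
24 | angelic acid, (2Z)-2-methylbut-2-enoic acid | C/C=C(/C)C(=O)O | starting material
25 | (2Z)-2-methylbut-2-enoic 2,4,6-trichlorobenzoic anhydride | C/C=C(/C)C(=O)OC(=O)c1c(Cl)cc(Cl)cc1Cl | intermediate
26 | (3R,3aS,4S,8R,8aS)-3-hydroxy-4-[(4-methoxybenzoyl)oxy]-6,8a-dimethyl-3-(propan-2-yl)-1,2,3,3a,4,5,8,8a-octahydroazulen-8-yl (2Z)-2-methylbut-2-enoate (CNP0168729.1) | C/C=C(/C)C(=O)O[C@@H]1C=C(C)C[C@H](OC(=O)c2ccc(OC)cc2)[C@@H]2[C@]1(C)CC[C@@]2(O)C(C)C | target

Total step count: 14. Longest linear sequence: 14 steps (from acrolein 1 to 26).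

Steps most likely to fail

Step 7. The 1,3-induction in the 5-exo-dig closure may be too weak, so that the boron-bearing carbon forms with low facial selectivity; slow capture of the hindered primary radical may also let hydrogen-atom transfer compete. The fallback moves control of C3 from the kinetic radical closure to a thermodynamic aldol equilibrium. It sets out from 17, which after an unselective annulation and steps 8 and 9 would be accompanied by its C3 epimer, the epimeric hydroxy aldehyde F1. Catalytic base (DBU or Ba(OH)2, THF, rt) should open 17 and F1 alike by retro-aldol cleavage of C3–C3a to one open-chain keto aldehyde, (3S)-3-[(1R)-1-{[tert-butyl(dimethyl)silyl]oxy}prop-2-en-1-yl]-3,7-dimethyl-6-oxooctanal F2. Keto aldehyde F2 should re-close by 5-enolexo aldol addition of the aldehyde enolate to the isopropyl ketone. The equilibrium is expected to favour the isomer with isopropyl anti to formyl and cis-1,3 to the large C8a substituent, and with the hydroxyl hydrogen-bonded to the formyl group. The fallback comes back to the route at 17.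

Step 10. Facial control by the magnesium chelate may be lost or reversed, so that the methallyl group is delivered to the other aldehyde face. The fallback sets C4 by stereoinversion at the carbinol instead of by face-selective addition. It sets out from 17: the Grignard addition is run as in step 10 and the C4-epimeric diol F3 is separated from any 19, which continues as planned. Diol F3 is then esterified under Mitsunobu conditions (4-methoxybenzoic acid, PPh3, DIAD, toluene, 0 °C → rt). SN2 displacement of the oxyphosphonium group by the carboxylate inverts C4 and installs the aryl ester in one operation, the tertiary C3 hydroxyl being inert, and should give the acyclic 4-methoxybenzoate F4. Ring-closing metathesis of F4 under the conditions of step 11 closes the seven-membered ring with loss of ethene, and the fallback comes back to the route at 22.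

Step 11. The ruthenium carbene may fail to turn over at the hindered 1,1-disubstituted alkene next to the neopentyl-type allylic silyl ether, so that dimerisation through the vinyl group or double-bond migration takes over. The fallback forms C6=C7 by reductive carbonyl coupling instead of metathesis. It sets out from 19: the 1,3-diol is masked with 2,2-dimethoxypropane (camphorsulfonic acid cat., CH2Cl2, rt) as the isopropylidene acetal F5, so that no β-hydroxy ketone is exposed later. Ozonolysis of both terminal alkenes of F5 (O3, CH2Cl2/MeOH, −78 °C; then PPh3) gives the keto aldehyde F6, a C6 methyl ketone and a C7 aldehyde. Intramolecular McMurry coupling of F6 (TiCl3, Zn–Cu couple, DME, reflux, high dilution) should close the trisubstituted cycloheptene and give the bicyclic acetal F7. Acetal F7 is hydrolysed (80% aq AcOH, THF, rt), which should leave the hindered secondary silyl ether in place, and the fallback comes back to the route at 20.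

Further compounds
F1 | step 7 | C3 epimer of hydroxy aldehyde 17 (hydroxyl trans to the C8a methyl, C3a configuration not fixed) | C=C[C@@H](O[Si](C)(C)C(C)(C)C)[C@@]1(C)CC[C@](O)(C(C)C)C1C=O
F2 | step 7 | (3S)-3-[(1R)-1-{[tert-butyl(dimethyl)silyl]oxy}prop-2-en-1-yl]-3,7-dimethyl-6-oxooctanal | C=C[C@@H](O[Si](C)(C)C(C)(C)C)[C@](C)(CC=O)CCC(=O)C(C)C
F3 | step 10 | C4 epimer of diol 19, (1R,2S,3S)-3-[(1R)-1-{[tert-butyl(dimethyl)silyl]oxy}prop-2-en-1-yl]-2-[(1R)-1-hydroxy-3-methylbut-3-en-1-yl]-3-methyl-1-(propan-2-yl)cyclopentan-1-ol | C=C[C@@H](O[Si](C)(C)C(C)(C)C)[C@@]1(C)CC[C@@](O)(C(C)C)[C@@H]1[C@H](O)CC(C)=C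
F4 | step 10 | (1S)-1-[(1S,2R,5S)-5-[(1R)-1-{[tert-butyl(dimethyl)silyl]oxy}prop-2-en-1-yl]-2-hydroxy-5-methyl-2-(propan-2-yl)cyclopentyl]-3-methylbut-3-en-1-yl 4-methoxybenzoate | C=C[C@@H](O[Si](C)(C)C(C)(C)C)[C@@]1(C)CC[C@@](O)(C(C)C)[C@@H]1[C@@H](OC(=O)c2ccc(OC)cc2)CC(C)=C
F5 | step 11 | isopropylidene acetal of diol 19 (2,2-dimethyl-1,3-dioxane across the C3 and C4 oxygens, all stereocentres as in 19) | C=C[C@@H](O[Si](C)(C)C(C)(C)C)[C@@]1(C)CC[C@]2(C(C)C)OC(C)(C)O[C@@H](CC(C)=C)[C@H]12
F6 | step 11 | keto aldehyde from double ozonolysis of F5 (C6 methyl ketone, C7 aldehyde, acetal retained) | O=C[C@@H](O[Si](C)(C)C(C)(C)C)[C@@]1(C)CC[C@]2(C(C)C)OC(C)(C)O[C@@H](CC(C)=O)[C@H]12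
F7 | step 11 | isopropylidene acetal of bicyclic diol 20 (all stereocentres as in 20) | CC(C)(C)[Si](C)(C)O[C@@H]1C=C(C)C[C@@H]2OC(C)(C)O[C@@]3(C(C)C)CC[C@@]1(C)[C@@H]23
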